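**Plan**

1. Cuts: (a) both acetates and both C3 ketones, back to a tetraol; (b) the bond between the two CH2 groups of the bridge; (c) in each decahydro-1-benzoxepine half (locants O1, C2 gem-dimethyl, C3, C4, C5, C5a angular methyl, C6 bridge carbon, C7 methyl/oxygen, C8, C9, C9a) the O1–C2 and C5a–C6 bonds together; (d) the acyclic C15 chain into geranyl bromide, methyl acetoacetate and a Me3SiCH2 unit.
2. Enabling feature: O1 joins a fully substituted C2 (oxygenated C3 beside it) to C9a, and C9a sits next to quaternary C5a. This is the imprint of two trisubstituted epoxides placed 1,5 on a terpenoid chain: the inner epoxide oxygen can open the outer epoxide at its tertiary carbon, and the epoxonium ion so formed can be opened at tertiary C5a by an allylsilane.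
3. Forward order: chain assembly, double Shi epoxidation, one cascade that closes the oxepane and then the cyclohexane, split of the bicyclic bromide into a 7-hydroxy radical precursor and a 6-methylidene-7-ketone, radical union of the halves, methyl addition, oxidation, acetylation.
4. Stereochemistry: C3 and C9a (retention) and C5a (inversion) come from the Shi epoxides; C6 from the Z-allylsilane in a chair (in the ketone half from axial hydrogen delivery). The two halves differ only at C7: equatorial oxygen (7S) by O2 capture, axial oxygen (7R) by equatorial Grignard attack, both steered by the axial C5a methyl.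

Key step: step 7

Remark: the L-configured Shi ketone (enantiomer of the D-fructose-derived catalyst, made from L-sorbose) is taken as an available catalyst whose induction mirrors that of the D-ketone (R,R epoxides from E-trisubstituted alkenes); enolates, alkoxides, the epoxonium ion and radicals are transient species, described in the Why lines and not numbered.

**Route**

Step 1
Reactants: 1 methyl acetoacetate; 2 geranyl bromide
Product: 3 methyl (6E)-7,11-dimethyl-3-oxododeca-6,10-dienoate
Conditions: NaH, THF, 0 °C; n-BuLi, 0 °C; then 2, 0 °C → rt; aq. HCl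
Reagents that add atoms: none
Why: γ-Alkylation of the acetoacetate dianion, whose terminal carbanion is the more reactive site and displaces the allylic bromide by SN2 without touching the E-alkene.

Step 2
Reactants: 3 β-keto ester
Product: 4 methyl (2Z,6E)-3-[(diethoxyphosphoryl)oxy]-7,11-dimethyldodeca-2,6,10-trienoate
Conditions: NaH, Et2O, 0 °C; ClP(O)(OEt)2
Reagents that add atoms: diethyl chlorophosphate, CCOP(=O)(Cl)OCC
Why: O-Phosphorylation of the chelated sodium enolate of a β-keto ester in ether should give the Z enol phosphate (phosphate cis to the ester).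

Step 3
Reactants: 4 Z enol phosphate
Product: 5 methyl (2Z,6E)-7,11-dimethyl-3-[(trimethylsilyl)methyl]dodeca-2,6,10-trienoate
Conditions: Me3SiCH2MgCl, Ni(acac)2 (5 mol %), THF, 0 °C → rt
Reagents that add atoms: (trimethylsilyl)methylmagnesium chloride, C[Si](C)(C)C[Mg]Cl
Why: Nickel-catalysed Kumada-type coupling of an enol phosphate with a Grignard reagent proceeds with retention of alkene geometry, so the CH2SiMe3 group ends cis to the ester.

Step 4
Reactants: 5 silylmethyl trienoate
Product: 6 methyl (2Z)-5-[(2S,3S)-3-{2-[(2S)-3,3-dimethyloxiran-2-yl]ethyl}-3-methyloxiran-2-yl]-3-[(trimethylsilyl)methyl]pent-2-enoate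
Conditions: L-configured Shi ketone (40 mol %), Oxone, K2CO3, Bu4NHSO4, Na2B4O7/Na2EDTA buffer, MeCN–CH2(OMe)2–H2O, 0 °C
Reagents that add atoms: Oxone (active component potassium peroxymonosulfate), [K+].[O-]S(=O)(=O)OO
Why: Shi asymmetric epoxidation, in which the chiral dioxirane attacks the two electron-rich trisubstituted alkenes through the spiro transition state (S,S and S epoxides from the L-ketone) and leaves the ester-conjugated alkene alone.

Step 5
Reactants: 6 bis-epoxy ester
Product: 7 (2Z)-5-[(2S,3S)-3-{2-[(2S)-3,3-dimethyloxiran-2-yl]ethyl}-3-methyloxiran-2-yl]-3-[(trimethylsilyl)methyl]pent-2-en-1-ol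
Conditions: i-Bu2AlH (2.2 equiv), CH2Cl2, −78 °C; Rochelle salt work-up
Reagents that add atoms: none
Why: 1,2-Reduction of an α,β-unsaturated ester by i-Bu2AlH at low temperature, to which trisubstituted epoxides are inert, converts the deactivated enoate into a nucleophilic allylsilane.

Step 6
Reactants: 7 allylic alcohol
Product: 8 tert-butyldimethylsilyl ether of 7
Conditions: TBSCl, imidazole, CH2Cl2, 0 °C
Reagents that add atoms: tert-butyldimethylsilyl chloride, CC(C)(C)[Si](C)(C)Cl
Why: Standard silylation under basic conditions masks the allylic hydroxyl as a poorly ionising, weakly basic ether before the Lewis acid step.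

Step 7
Reactants: 8 bis-epoxy (Z)-allylsilane
Product: 10 (3S,5aS,6R,9aS)-6-(hydroxymethyl)-2,2,5a-trimethyl-7-methylidenedecahydro-1-benzoxepin-3-ol, via bicyclic bis-silyl ether 9 (not isolated)
Conditions: TMSOTf (0.5 equiv), 2,6-di-tert-butyl-4-methylpyridine, CH2Cl2, −78 °C; then Bu4NF, THF, 0 °C → rt
Reagents that add atoms: none
Why: Silylation of the terminal 2,2-dimethyloxirane by TMSOTf makes its tertiary carbon electrophilic, the oxygen of the neighbouring oxirane attacks it (this forms the O1–C2 bond) to give a fused bicyclic epoxonium ion, and the γ-carbon of the (Z)-allylsilane opens that ion at the tertiary carbon that becomes C5a, the β-silyl cation losing Me3Si+ to leave the 7-methylidene group and carry the chain. The closest known reaction types are the silyl triflate-promoted tandem oxa-/carbacyclization of 1,5-bis-epoxides ended by a carbon π-nucleophile and the epoxide-initiated allylsilane cyclization. The oxepane closes by endo attack at the more substituted epoxide carbon (a six-membered oxonium ring that becomes the seven-membered ether once the C5a–O bond is cut), and the cyclohexane closes by 6-endo-trig attack of the alkene with endo, backside opening of the epoxonium ion through a chair transition state. C3 and C9a keep the configurations set in the Shi epoxidation because their C–O bonds are never broken, C5a is inverted so the ring fusion is trans, and C6 is fixed by the Z geometry of the allylsilane in the chair, which places the CH2OTBS group equatorial and the new C6–H anti to the angular methyl. The step needs endo regioselectivity at both epoxides and reaction at the epoxides in preference to the allylic silyl ether; the methyl groups that make both attacked carbons tertiary should secure the first, and the low basicity of the silyl ether, the hindered base and −78 °C the second.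

Step 8
Reactants: 10 bicyclic diol
Product: 11 (3S,5aS,6R,9aS)-6-(bromomethyl)-2,2,5a-trimethyl-7-methylidenedecahydro-1-benzoxepin-3-ol
Conditions: CBr4, PPh3, 2,6-lutidine, CH2Cl2, 0 °C
Reagents that add atoms: carbon tetrabromide, BrC(Br)(Br)Br
Why: Appel bromination should act on the primary alcohol only, because SN2 displacement at the secondary C3 carbinol flanked by the quaternary C2 is far slower.

Step 9
Reactants: 11 homoallylic bromide
Product: 13 (3S,5aS,6S,7S,9aS)-6-(bromomethyl)-2,2,5a,7-tetramethyldecahydro-1-benzoxepine-3,7-diol, via tertiary hydroperoxide 12 (not isolated)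
Conditions: Mn(dpm)3 (10 mol %), PhSiH3, O2 (1 atm), i-PrOH–CH2Cl2, 0 °C; then PPh3
Reagents that add atoms: dioxygen, O=O
Why: Mukaiyama hydration (metal hydride hydrogen atom transfer) puts hydrogen on the CH2 terminus, and the tertiary C7 radical should capture O2 from the equatorial α face because the axial face is blocked by the syn-axial C5a methyl, giving equatorial 7-OH and axial 7-CH3 after phosphine reduction of the hydroperoxide.

Step 10
Reactants: 11 homoallylic bromide
Product: 15 (3S,5aS,9aS)-3-hydroxy-2,2,5a-trimethyl-6-methylideneoctahydro-1-benzoxepin-7(2H)-one, via β-bromo ketone 14 (not isolated)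
Conditions: O3, CH2Cl2, −78 °C; PPh3, −78 °C → rt; then Et3N, 0 °C
Reagents that add atoms: ozone, [O-][O+]=O
Why: Ozonolysis of the 1,1-disubstituted alkene gives the C7 ketone, and the resulting β-bromo ketone loses HBr by E1cB elimination to the α-methylene ketone, which cannot isomerise into the ring because C5a is quaternary.

Step 11
Reactants: 13 bromo diol; 15 α-methylene ketone (1.5 equiv)
Product: 16 (3S,5aS,6S,9aS)-6-{2-[(3S,5aS,6S,7S,9aS)-3,7-dihydroxy-2,2,5a,7-tetramethyldecahydro-1-benzoxepin-6-yl]ethyl}-3-hydroxy-2,2,5a-trimethyloctahydro-1-benzoxepin-7(2H)-one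
Conditions: (Me3Si)3SiH (slow addition), AIBN, PhMe, 80 °C
Reagents that add atoms: none
Why: Giese radical conjugate addition, in which the primary radical from bromine abstraction adds to the unsubstituted terminus of the enone and the α-keto radical takes hydrogen axially from the α face, anti to the angular methyl, to give the equatorial side chain, which is also the thermodynamic epimer at this enolisable centre.

Step 12
Reactants: 16 keto triol
Product: 17 (3S,5aS,6S,7R,9aS)-6-{2-[(3S,5aS,6S,7S,9aS)-3,7-dihydroxy-2,2,5a,7-tetramethyldecahydro-1-benzoxepin-6-yl]ethyl}-2,2,5a,7-tetramethyldecahydro-1-benzoxepine-3,7-diol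
Conditions: MeMgBr (excess), THF, −40 → 0 °C; aq. NH4Cl
Reagents that add atoms: methylmagnesium bromide, C[Mg]Br
Why: Grignard 1,2-addition to the cyclohexanone (after the hydroxyls are converted to magnesium alkoxides) should occur by equatorial attack, as for cyclohexanones with a syn-axial 3-methyl group, giving axial 7-OH and equatorial 7-CH3.

Step 13
Reactants: 17 tetraol
Product: 18 diketone diol (both C3 carbinols oxidised, both tertiary C7 alcohols free)
Conditions: Dess–Martin periodinane, NaHCO3, CH2Cl2, rt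
Reagents that add atoms: none
Why: Dess–Martin oxidation converts the two secondary alcohols to ketones and cannot oxidise the tertiary alcohols; no stereocentre that remains in the target is touched.

Step 14
Reactants: 18 diketone diol
Product: 19 target diacetate
Conditions: Ac2O, Sc(OTf)3 (5 mol %), MeCN, −20 °C
Reagents that add atoms: acetic anhydride, CC(=O)OC(C)=O
Why: Lewis acid-catalysed acylation with Ac2O acetylates hindered tertiary alcohols at low temperature, where ionisation and enol acetate formation at the ketones should not compete.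

**Compound list**

1 | methyl acetoacetate | COC(=O)CC(C)=O | starting material
2 | geranyl bromide, (2E)-1-bromo-3,7-dimethylocta-2,6-diene | CC(C)=CCC/C(C)=C/CBr | starting material
3 | methyl (6E)-7,11-dimethyl-3-oxododeca-6,10-dienoate | COC(=O)CC(=O)CC/C=C(\C)CCC=C(C)C | intermediate
4 | methyl (2Z,6E)-3-[(diethoxyphosphoryl)oxy]-7,11-dimethyldodeca-2,6,10-trienoate | COC(=O)/C=C(\OP(=O)(OCC)OCC)CC/C=C(\C)CCC=C(C)C | intermediate
5 | methyl (2Z,6E)-7,11-dimethyl-3-[(trimethylsilyl)methyl]dodeca-2,6,10-trienoate | COC(=O)/C=C(\C[Si](C)(C)C)CC/C=C(\C)CCC=C(C)C | intermediate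
6 | methyl (2Z)-5-[(2S,3S)-3-{2-[(2S)-3,3-dimethyloxiran-2-yl]ethyl}-3-methyloxiran-2-yl]-3-[(trimethylsilyl)methyl]pent-2-enoate | COC(=O)/C=C(\C[Si](C)(C)C)CC[C@@H]1O[C@@]1(C)CC[C@@H]1OC1(C)C | intermediate
7 | (2Z)-5-[(2S,3S)-3-{2-[(2S)-3,3-dimethyloxiran-2-yl]ethyl}-3-methyloxiran-2-yl]-3-[(trimethylsilyl)methyl]pent-2-en-1-ol | OC/C=C(\C[Si](C)(C)C)CC[C@@H]1O[C@@]1(C)CC[C@@H]1OC1(C)C | intermediate
8 | tert-butyldimethylsilyl ether of 7 | CC(C)(C)[Si](C)(C)OC/C=C(\C[Si](C)(C)C)CC[C@@H]1O[C@@]1(C)CC[C@@H]1OC1(C)C | intermediate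
9 | tert-butyl{[(3S,5aS,6R,9aS)-2,2,5a-trimethyl-7-methylidene-3-[(trimethylsilyl)oxy]decahydro-1-benzoxepin-6-yl]methoxy}dimethylsilane (trans-fused, CH2O equatorial) | CC(C)(C)[Si](C)(C)OC[C@H]1[C@]2(C)CC[C@H](O[Si](C)(C)C)C(C)(C)O[C@H]2CCC1=C | intermediate (not isolated)
10 | (3S,5aS,6R,9aS)-6-(hydroxymethyl)-2,2,5a-trimethyl-7-methylidenedecahydro-1-benzoxepin-3-ol | OC[C@H]1[C@]2(C)CC[C@H](O)C(C)(C)O[C@H]2CCC1=C | intermediate
11 | (3S,5aS,6R,9aS)-6-(bromomethyl)-2,2,5a-trimethyl-7-methylidenedecahydro-1-benzoxepin-3-ol | BrC[C@H]1[C@]2(C)CC[C@H](O)C(C)(C)O[C@H]2CCC1=C | intermediate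
12 | (3S,5aS,6S,7S,9aS)-6-(bromomethyl)-7-hydroperoxy-2,2,5a,7-tetramethyldecahydro-1-benzoxepin-3-ol (OOH equatorial) | BrC[C@H]1[C@]2(C)CC[C@H](O)C(C)(C)O[C@H]2CC[C@]1(C)OO | intermediate (not isolated)
13 | (3S,5aS,6S,7S,9aS)-6-(bromomethyl)-2,2,5a,7-tetramethyldecahydro-1-benzoxepine-3,7-diol (7-OH equatorial, 7-CH3 axial) | BrC[C@H]1[C@]2(C)CC[C@H](O)C(C)(C)O[C@H]2CC[C@]1(C)O | intermediate
14 | (3S,5aS,6S,9aS)-6-(bromomethyl)-3-hydroxy-2,2,5a-trimethyloctahydro-1-benzoxepin-7(2H)-one | BrC[C@H]1[C@]2(C)CC[C@H](O)C(C)(C)O[C@H]2CCC1=O | intermediate (not isolated)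
15 | (3S,5aS,9aS)-3-hydroxy-2,2,5a-trimethyl-6-methylideneoctahydro-1-benzoxepin-7(2H)-one | C=C1[C@]2(C)CC[C@H](O)C(C)(C)O[C@H]2CCC1=O | intermediate
16 | (3S,5aS,6S,9aS)-6-{2-[(3S,5aS,6S,7S,9aS)-3,7-dihydroxy-2,2,5a,7-tetramethyldecahydro-1-benzoxepin-6-yl]ethyl}-3-hydroxy-2,2,5a-trimethyloctahydro-1-benzoxepin-7(2H)-one | C(C[C@H]1[C@]2(C)CC[C@H](O)C(C)(C)O[C@H]2CCC1=O)[C@H]1[C@]2(C)CC[C@H](O)C(C)(C)O[C@H]2CC[C@]1(C)O | intermediate
17 | (3S,5aS,6S,7R,9aS)-6-{2-[(3S,5aS,6S,7S,9aS)-3,7-dihydroxy-2,2,5a,7-tetramethyldecahydro-1-benzoxepin-6-yl]ethyl}-2,2,5a,7-tetramethyldecahydro-1-benzoxepine-3,7-diol (7-OH axial in the 7R half, equatorial in the 7S half) | C(C[C@H]1[C@]2(C)CC[C@H](O)C(C)(C)O[C@H]2CC[C@@]1(C)O)[C@H]1[C@]2(C)CC[C@H](O)C(C)(C)O[C@H]2CC[C@]1(C)O | intermediate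
18 | (5aS,6S,7R,9aS)-7-hydroxy-6-{2-[(5aS,6S,7S,9aS)-7-hydroxy-2,2,5a,7-tetramethyl-3-oxodecahydro-1-benzoxepin-6-yl]ethyl}-2,2,5a,7-tetramethyloctahydro-1-benzoxepin-3(2H)-one | C(C[C@H]1[C@]2(C)CCC(=O)C(C)(C)O[C@H]2CC[C@@]1(C)O)[C@H]1[C@]2(C)CCC(=O)C(C)(C)O[C@H]2CC[C@]1(C)O | intermediate
19 | (5aS,6S,7R,9aS)-6-{2-[(5aS,6S,7S,9aS)-7-acetoxy-2,2,5a,7-tetramethyl-3-oxodecahydro-1-benzoxepin-6-yl]ethyl}-2,2,5a,7-tetramethyl-3-oxodecahydro-1-benzoxepin-7-yl acetate (CNP0325605.1) | CC(=O)O[C@]1(C)CC[C@@H]2OC(C)(C)C(=O)CC[C@@]2(C)[C@@H]1CC[C@H]1[C@]2(C)CCC(=O)C(C)(C)O[C@H]2CC[C@]1(C)OC(C)=O | target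

**Step count**

Total: 14 steps. Longest linear sequence: 13 steps (1–9, then 11–14; step 10 is the parallel branch from 11).

**Steps most likely to fail**

1. Step 7 (cascade). The epoxonium ion may collapse before the carbon–carbon bond forms (exo opening to smaller cyclic ethers, hydride shift, capture by triflate), or the allylic silyl ether may ionise with 1,4-loss of the silyl group. The fallback sets out from 3 and returns at 10, replacing the allylsilane by an enol silane as the terminating nucleophile. β-Keto ester 3 is silylated (TBSOTf, Et3N) to the Z silyl enol ether methyl (2Z,6E)-3-[(tert-butyldimethylsilyl)oxy]-7,11-dimethyldodeca-2,6,10-trienoate F1. Shi epoxidation of its two isolated alkenes with the L-ketone gives the bis-epoxide F2. The silyl triflate cascade (TBSOTf, hindered pyridine, −78 °C) is now ended by the enol silane, with transfer of the silyl group to the C3 oxygen, and gives the bicyclic β-keto ester 3-O-silyl ether F3. This is desilylated in the same flask (Bu4NF) to the hydroxy keto ester F4, in which the C6 ester is equatorial by enolisation. Takai–Lombardo methylenation (Zn, CH2Br2, TiCl4) of the ketone gives the methylidene ester F5, and LiAlH4 reduction of the ester returns to diol 10.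

2. Step 11 (radical union). The primary radical may be reduced by the silane before it adds, and the α-methylene ketone may telomerise, both at the cost of two advanced fragments. The fallback sets out from 15 (with 13 as partner) and returns at 17, replacing the radical addition by an alkyl–alkyl cross-coupling. MeLi adds 1,2 to enone 15 by equatorial attack to give the allylic diol (3S,5aS,7R,9aS)-2,2,5a,7-tetramethyl-6-methylidenedecahydro-1-benzoxepine-3,7-diol F6. Hydroboration with excess 9-BBN from the α face (anti to the angular methyl) gives the B-alkyl-9-borabicyclononane F7, with C6–H axial; it is drawn with free hydroxyls, which are masked in the flask as O-boryl ethers by the excess borane. Nickel-catalysed alkyl–alkyl Suzuki–Miyaura coupling of F7 with bromide 13 (NiCl2·glyme, trans-N,N'-dimethylcyclohexane-1,2-diamine, KOt-Bu, i-BuOH, dioxane, rt) returns to tetraol 17.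

3. Step 9 (hydration). Facial selectivity in oxygen capture by the tertiary radical may be poor, giving the axial alcohol as well. The fallback sets out from 10 and returns at 13, replacing radical hydration by epoxidation and hydride opening. mCPBA (NaHCO3, CH2Cl2) epoxidises the methylidene group of 10 from the less hindered α face to the spiro-epoxide F8 (epoxide oxygen equatorial, CH2 axial). LiAlH4 opens it at the CH2 terminus to the triol (3S,5aS,6R,7S,9aS)-6-(hydroxymethyl)-2,2,5a,7-tetramethyldecahydro-1-benzoxepine-3,7-diol F9. Appel bromination of its primary alcohol (CBr4, PPh3) returns to 13.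

**Further compounds**

F1 | step 7 | methyl (2Z,6E)-3-[(tert-butyldimethylsilyl)oxy]-7,11-dimethyldodeca-2,6,10-trienoate | COC(=O)/C=C(\O[Si](C)(C)C(C)(C)C)CC/C=C(\C)CCC=C(C)C
F2 | step 7 | methyl (2Z)-3-[(tert-butyldimethylsilyl)oxy]-5-[(2S,3S)-3-{2-[(2S)-3,3-dimethyloxiran-2-yl]ethyl}-3-methyloxiran-2-yl]pent-2-enoate | COC(=O)/C=C(\O[Si](C)(C)C(C)(C)C)CC[C@@H]1O[C@@]1(C)CC[C@@H]1OC1(C)C
F3 | step 7 | methyl (3S,5aS,6S,9aS)-3-[(tert-butyldimethylsilyl)oxy]-2,2,5a-trimethyl-7-oxodecahydro-1-benzoxepine-6-carboxylate | COC(=O)[C@H]1[C@]2(C)CC[C@H](O[Si](C)(C)C(C)(C)C)C(C)(C)O[C@H]2CCC1=O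
F4 | step 7 | methyl (3S,5aS,6S,9aS)-3-hydroxy-2,2,5a-trimethyl-7-oxodecahydro-1-benzoxepine-6-carboxylate | COC(=O)[C@H]1[C@]2(C)CC[C@H](O)C(C)(C)O[C@H]2CCC1=O
F5 | step 7 | methyl (3S,5aS,6R,9aS)-3-hydroxy-2,2,5a-trimethyl-7-methylidenedecahydro-1-benzoxepine-6-carboxylate | COC(=O)[C@H]1[C@]2(C)CC[C@H](O)C(C)(C)O[C@H]2CCC1=C
F6 | step 11 | (3S,5aS,7R,9aS)-2,2,5a,7-tetramethyl-6-methylidenedecahydro-1-benzoxepine-3,7-diol | C=C1[C@]2(C)CC[C@H](O)C(C)(C)O[C@H]2CC[C@@]1(C)O
F7 | step 11 | 9-{[(3S,5aS,6S,7R,9aS)-3,7-dihydroxy-2,2,5a,7-tetramethyldecahydro-1-benzoxepin-6-yl]methyl}-9-borabicyclo[3.3.1]nonane | C([C@H]1[C@]2(C)CC[C@H](O)C(C)(C)O[C@H]2CC[C@@]1(C)O)B1C2CCCC1CCC2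
F8 | step 9 | spiro-epoxide of 10 at C7 (epoxide oxygen equatorial, CH2 axial), 6-(hydroxymethyl)-2,2,5a-trimethyloctahydro-2H-spiro[1-benzoxepine-7,2'-oxiran]-3-ol | OC[C@H]1[C@]2(C)CC[C@H](O)C(C)(C)O[C@H]2CC[C@]1(C3)O3
F9 | step 9 | (3S,5aS,6R,7S,9aS)-6-(hydroxymethyl)-2,2,5a,7-tetramethyldecahydro-1-benzoxepine-3,7-diol | OC[C@H]1[C@]2(C)CC[C@H](O)C(C)(C)O[C@H]2CC[C@]1(C)O
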